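The noon run has an emptying time of 3.42 d, where I mean the time the charge of solid substrate takes at the early rate of product, and the midnight run has 2.29 d, shorter by a ratio of 1.49 against a catalyst ratio of 1.50.

| flask | solid substrate | free catalyst | remark | time |
|---|---|---|---|---|
| noon | 0.80 M | 2 mM | run made earlier |  |
| midnight | 0.80 M | 3 mM | run made earlier |  |
| flask | 0.80 M | 4.0 mM |  | 5.0 d |

| noon: time / d | noon: product / % | midnight: time / d | midnight: product / % |
|---|---|---|---|
| 0.417 | 12.2 | 1.04 | 45.4 |
| 1.25 | 36.6 | 2.08 | 76.7 |
| 2.00 | 57.8 | 3.00 | 85.9 |
| 3.00 | 73.6 | 4.00 | 87.8 |
| 5.00 | 83.6 | 5.00 | 89.7 |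
| 6.00 | 85.6 | 6.00 | 91.5 |

(standard deviation of a reading: 0.5 percentage points)

- solid substrate is a solid; its amount is given per volume of the solution
- at the start none of the solid substrate is in solution

- larch: doubling the solubility of the solid substrate, all else as stated
- cedar: doubling the dissolution coefficient of the solid substrate, all else as stated
- elm: doubling the amount of free catalyst, all else as stated

- product at 5.0 d, in percent of the solid substrate charged
- the change that raises the amount of product at 5.0 d, in percent of the solid substrate charged most ("none" if none brings more than 2 percentage points) (larch / cedar / elm / none)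
- amount of product at 5.0 d, in percent of the solid substrate charged, after cedar

So I scale inversely with free catalyst and give the flask 1.72 d; this emptying time is what I carry, and I reckon with the fraction left, not the fraction made.

It is the first rung of my ladder, and its straight line serves for the early readings alone: at 2.08 d the midnight run reads 76.7%, lower than the 90.8% on its line. The next rung comes from the midnight run, whose fraction left falls from 14.1% at 3.00 d to 8.50% at 6.00 d, a pseudo-first-order tail of 0.169 d⁻¹, which is a half-life of 4.11 d, longer than the emptying time. The asked 5.0 d is longer still, so I expect the flask to end on its tail. I match the midnight reading at 3.00 d to the flask at 2.25 d, let the fraction left decay from there, and commit to 91.1%.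

The forecast, a little higher, says 91.5% (89.5% to 93.5%), and 95% after cedar (92.5% to 97.5%), and it names larch as best, holding that “That tail is dissolution-limited”.

The flask gives 92.8%, and 92.8% after cedar.

    starting material ⇌ dormant form (K = 1.40, k = 0.00870 h⁻¹)
    catalyst intermediate → free catalyst + product (k = 31.0 h⁻¹)
    solid substrate ⇌ starting material, rate k3*(cs3 - [starting material]) while solid is left; crystals form when [starting material] > cs3 (solubility = 0.330 M, k = 0.900 h⁻¹)
    starting material + free catalyst ⇌ catalyst intermediate (K = 3.00 M⁻¹, k = 24.0 M⁻¹ h⁻¹)

The best change is elm, adding 3.8 percentage points, against 0.0096 points for cedar and −0.14 points for larch. By 2.50 d the dissolving has 100% of its turnover behind it, and at 5.00 d this flask holds 6.66% of the charge as dormant form against 0.534% as starting material. Its emptying time holds early: 0.500 d of 1.72 d gives 29.1%, and the flask stands at 27.0%. The neighbour with 0.0010 M of free catalyst has an emptying time of 6.87 d, longer than the 5.0 d it runs, so its line reaches 72.8%, and that neighbour gives 63.5%.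

The data come from a simulation on assumed constants; noise was put on by code.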